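# Proposed synthesis of (S)-2-(3-hydroxy-4,5-dimethoxyphenyl)-7,8-dimethoxychroman-4-one

**Numbering used throughout:** 1 pyrogallol; 2 dihydropyrogallol; 3 2,3-dimethoxycyclohex-2-en-1-one; 4 lithium enolate of 3; 5 6-acetyl-2,3-dimethoxycyclohex-2-en-1-one; 6 mono-silyl enol ether of 5; 7 lithium dienolate of 6; 8 bis-silyl diene; 9 3-hydroxy-4,5-dimethoxybenzaldehyde; 10 its benzyl ether; 11 silylated aldol adduct; 12 δ-hydroxy β-diketone; 13 tetrahydrochromenone; 14 benzyl-protected flavanone; 15 target.

## Analysis of the target

Compound 15 is a flavanone: a benzo ring A fused to a 2,3-dihydro-4H-pyran-4-one ring C, with ring B, a 3-hydroxy-4,5-dimethoxyphenyl group, on C2. C2 is the only stereocentre and is S; nothing else in the molecule can relay it, so a reagent or catalyst has to set it. C2 is benzylic, carries the ring oxygen O1 and lies β to the C4 carbonyl. Base, or hot strong acid, can therefore open ring C by a retro-oxa-Michael reaction to an achiral enone and racemise it. The free phenol on ring B and the aryl ketone are the other sensitive groups, and the phenol must be told apart from four methyl ethers. The difficulty is to form the C2–O1 bond of an electron-rich benzylic ether enantioselectively and then to keep every later step neutral or only mildly acidic. Ring A carries oxygen on three neighbouring carbons, C7 and C8 (methoxy) and C8a (O1), which is the pattern of pyrogallol. Ring A can therefore be carried as a 2,3-dimethoxycyclohex-2-enone whose carbonyl carbon becomes C8a and whose α′-carbon becomes C4a; in that form C4 and C8a are the two carbonyl carbons of a 1,3-diketone, and ring A is only two hydrogens (at C5 and C6) short of the arene.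

## Retrosynthetic reasoning

**O–benzyl bond of 15.** The ring B phenol is traced back to the benzyl ether 14. The phenol would bind the titanium catalyst and would be oxidised by a quinone, so it stays masked until the end. Hydrogenolysis is chosen for the release because it is neutral and cannot open ring C.

**C5–H and C6–H of 14.** Two hydrogens are added back to ring A to give 13. This is the move that turns the aryl ketone into a vinylogous ester of a 1,3-diketone. The forward step only has to remove two hydrogens from a cyclohexa-1,3-diene, with aromatisation as the driving force, and it does not touch C2.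

**O1–C8a and C2–C3 of 13.** Ring C is opened at the enol ether bond to the δ-hydroxy β-diketone 12, and 12 is cut at C2–C3 into the aldehyde 10 and the diene 8, which acts as a masked dianion of a 1,3-diketone. Cutting here, and not at C2–O1, means the carbinol C–O bond is made once, in the aldol step, and is never broken afterwards. The forward reaction has to deliver the terminal carbon of 8 to one face of 10 and then close the ring by dehydration. One step creates the ring, two skeletal bonds and the stereocentre.

**Two O–Si bonds of 8.** Diene 8 goes back through the mono-silyl enol ether 6 to the 1,3-diketone 5. The first silicon is placed on the enolised diketone, the second on the kinetic dienolate 7 of the methyl ketone.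

**C4–C4a bond of 5.** The acetyl group is removed from C6 of the cyclohexenone, leaving 3. Forward, the kinetic α′-enolate 4 of this vinylogous ester is C-acylated. This bond is cut because the α′-position of a 3-alkoxy enone is the one position that a hindered amide base deprotonates selectively.

**Two O–CH3 bonds and two C–H bonds of 3.** Compound 3 is the dimethyl ether of the reductone 2, which is pyrogallol 1 plus one molecule of hydrogen. Because the two hydroxyls of 2 are related by tautomerism, only one dimethyl ether can form, and the three oxygens of ring A come from 1 with their positions fixed.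

**O–benzyl bond of 10.** The aldehyde 10 is the benzyl ether of the commercial phenol 9, in which the methyl ethers and the free hydroxyl are already differentiated.

## Alternatives that were turned down

**Alternative 1:** carbonylative three-component annulation to a flavone.
- **Disconnection:** C4a–C4, C4–C3 and O1–C2, leading to 6-iodo-2,3-dimethoxyphenol A2, the ring B alkyne 1-(benzyloxy)-5-ethynyl-2,3-dimethoxybenzene A3 and carbon monoxide A4.
- **Forward key step:** with PdCl2(PPh3)2 in Et2NH, A2 would undergo carbonylative coupling with A3 and A4, and the resulting alkynyl ketone would close through its phenol oxygen to the flavone 2-(3-benzyloxy-4,5-dimethoxyphenyl)-7,8-dimethoxy-4H-chromen-4-one A1.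
- **For it:** three bonds and the ring in one catalytic step, a fully aromatic and robust product, and a convergent assembly. A3 is one step from 10. On convergence and step count it is at least as good as the chosen route.
- **Against it:** A1 is flat at C2. The stereocentre would have to be made afterwards by enantioselective 1,4-reduction of a C2=C3 bond that is deactivated by O1 and by an electron-rich aryl group. Over-reduction of the ketone and loss of the benzyl ether under hydrogen are likely side reactions. A2 also needs iodination ortho, not para, to the hydroxyl, which costs extra steps of directing-group chemistry.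
- **Comparison:** the chosen route gives up some convergence but makes C2 as an sp3 centre, in the same catalytic step that builds the ring, so no stage of the route has a planar C2 to be corrected.

**Alternative 2:** aryne annulation with a chiral hydroxy ester.
- **Disconnection:** O1–C8a and C4a–C4, leading to the iodo triflate 6-iodo-3-methoxy-2-(4,4,5,5-tetramethyl-1,3,2-dioxaborolan-2-yl)phenyl trifluoromethanesulfonate A6 and methyl (S)-3-(3-benzyloxy-4,5-dimethoxyphenyl)-3-hydroxypropanoate A7.
- **Forward key step:** iPrMgCl·LiCl would convert A6 into an aryne. The magnesium alkoxide of A7 would add at the aryne carbon next to the boron-bearing carbon, and the aryl anion so formed would attack the ester, giving (S)-2-(3-benzyloxy-4,5-dimethoxyphenyl)-7-methoxy-8-(4,4,5,5-tetramethyl-1,3,2-dioxaborolan-2-yl)chroman-4-one A5.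
- **For it:** the configuration at C2 is fixed beforehand in A7 by a well-established asymmetric reduction or aldol reaction, the carbinol C–O bond is not broken, and ring A is aromatic from the start. On the reliability of the stereocentre it is stronger than the chosen route.
- **Against it:** A6 is a densely substituted arene needing several steps. A secondary alkoxide is a sluggish aryne nucleophile and must attack next to a bulky boronate, which it can also complex. The β-alkoxy ester can undergo retro-aldol cleavage, and the ketone formed is exposed to the Grignard reagent. After the annulation the C–B bond must be oxidised and the new phenol methylated, and both operations normally use base, which threatens C2 through ring opening.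
- **Comparison:** the chosen route puts both ring A methoxy groups in place at the outset and needs only two neutral steps after the ring is formed.

**Alternative 3:** copper-catalysed aryl ether closure of a chiral diol.
- **Disconnection:** O1–C8a, leading to (1S,3S)-1-(2-bromo-3,4-dimethoxyphenyl)-3-(3-benzyloxy-4,5-dimethoxyphenyl)propane-1,3-diol A9.
- **Forward key step:** with CuI, 3,4,7,8-tetramethyl-1,10-phenanthroline and Cs2CO3, the hydroxyl at the ring B carbinol of A9 would couple with the aryl bromide with retention, giving (2S,4S)-2-(3-benzyloxy-4,5-dimethoxyphenyl)-7,8-dimethoxychroman-4-ol A8. Oxidation at C4 would then give 14.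
- **For it:** the closure cannot racemise C2, only the distal hydroxyl can form a ring, and no base-sensitive flavanone is present during the coupling. The stereocentre again comes from established asymmetric carbonyl chemistry. On these points it is as strong as the chosen route.
- **Against it:** the bromide lies between a methoxy group and a branched benzylic substituent, a hindered site for copper. Two benzylic alcohols are heated with carbonate. C4 must be reduced to the alcohol to survive the coupling and then oxidised back, so a stereocentre and two redox steps are spent for nothing. The ortho-brominated ring A ketone fragment needed for A9 adds further steps.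
- **Comparison:** the chosen route keeps C4 at the ketone level throughout and forms the ring and the stereocentre together, at the price of one late dehydrogenation.

Key step: step 7

Remark on the chemistry: the facial sense of the BINOL–titanium aldol addition is taken from that generally found with aryl aldehydes ((S)-ligand, attack on the Si face, S carbinol). If it were reversed with diene 8, (R)-BINOL would be used and nothing else in the route would change.

## Route

Step 1
Reactants: 1 pyrogallol (benzene-1,2,3-triol)
Product: 2 dihydropyrogallol (2,3-dihydroxycyclohex-2-en-1-one)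
Conditions: H2 (70–100 atm), Raney Ni, aq NaOH (1.1 equiv), 50 °C; then aq HCl, 0 °C
Reagents that add atoms: none
Why: Partial catalytic hydrogenation of a phenolate: the monosodium salt of 1 reacts through its keto tautomer, one C=C is saturated, and the product is held as the enolate of a vinylogous acid (a reductone), which resists further reduction; this is the reaction type by which resorcinol is reduced to cyclohexane-1,3-dione.

Step 2
Reactants: 2 dihydropyrogallol
Product: 3 2,3-dimethoxycyclohex-2-en-1-one
Conditions: Me2SO4 (2.3 equiv), K2CO3, acetone, reflux, under N2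
Reagents that add atoms: dimethyl sulfate, COS(=O)(=O)OC
Why: Double Williamson-type O-alkylation of the enediol: carbonate deprotonates the vinylogous acid hydroxyl and the enol hydroxyl, and the hard electrophile should methylate oxygen in preference to carbon; the two hydroxyls of 2 are related by tautomerism, so only one dimethyl ether can form.

Step 3
Reactants: 3 2,3-dimethoxycyclohex-2-en-1-one
Product: 5 6-acetyl-2,3-dimethoxycyclohex-2-en-1-one, via lithium enolate 4 (not isolated)
Conditions: LiN(iPr)2, THF, −78 °C; then 1-acetylbenzotriazole, −78 °C → 0 °C; aq NH4Cl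
Reagents that add atoms: 1-acetyl-1H-benzotriazole, CC(=O)n1nnc2ccccc12
Why: Stork–Danheiser-type kinetic deprotonation of the vinylogous ester takes the α′-proton at C6 and not the γ-proton at C4, and the lithium enolate 4 is C-acylated by the N-acylbenzotriazole (crossed Claisen-type acylation), an acyl donor known to convert ketone enolates into 1,3-diketones without O-acylation.

Step 4
Reactants: 5 6-acetyl-2,3-dimethoxycyclohex-2-en-1-one
Product: 6 1-[3,4-dimethoxy-2-(trimethylsilyloxy)cyclohexa-1,3-dien-1-yl]ethan-1-one
Conditions: Me3SiCl, Et3N, toluene, rt; filtration under Ar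
Reagents that add atoms: chlorotrimethylsilane, C[Si](C)(C)Cl
Why: O-silylation of the enol form of a 1,3-diketone with a silyl chloride and an amine base; in such cis-β-silyloxy enones silicon can move between the two oxygens, so which oxygen is silylated first should not matter for step 5.

Step 5
Reactants: 6 1-[3,4-dimethoxy-2-(trimethylsilyloxy)cyclohexa-1,3-dien-1-yl]ethan-1-one
Product: 8 3,4-dimethoxy-2-(trimethylsilyloxy)-1-[1-(trimethylsilyloxy)ethenyl]cyclohexa-1,3-diene, via lithium dienolate 7 (not isolated)
Conditions: LiN(iPr)2, THF, −78 °C; then Me3SiCl, −78 °C → rt; pentane, filtration under Ar, used crude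
Reagents that add atoms: chlorotrimethylsilane, C[Si](C)(C)Cl
Why: Kinetic deprotonation of the methyl ketone by the hindered amide at −78 °C gives the cross-conjugated dienolate 7, which the chlorosilane traps on oxygen; this is the standard second stage in the preparation of 1,3-bis(silyloxy)-1,3-dienes from 1,3-diketones.

Step 6
Reactants: 9 3-hydroxy-4,5-dimethoxybenzaldehyde
Product: 10 3-benzyloxy-4,5-dimethoxybenzaldehyde
Conditions: BnBr, K2CO3, DMF, 60 °C
Reagents that add atoms: benzyl bromide, BrCc1ccccc1
Why: Williamson ether synthesis on the only free phenol; the benzyl ether tolerates the titanium catalyst, CF3CO2H and the quinone oxidant and is removed at the end without base.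

Step 7
Reactants: 8 3,4-dimethoxy-2-(trimethylsilyloxy)-1-[1-(trimethylsilyloxy)ethenyl]cyclohexa-1,3-diene; 10 3-benzyloxy-4,5-dimethoxybenzaldehyde
Product: 13 (S)-2-(3-benzyloxy-4,5-dimethoxyphenyl)-7,8-dimethoxy-2,3,5,6-tetrahydro-4H-chromen-4-one, via silylated aldol adduct 11 (not isolated), via hydroxy diketone 12 (not isolated)
Conditions: Ti(OiPr)4 (10 mol %), (S)-BINOL (12 mol %), 4 Å MS, THF, −78 °C → −20 °C; then CF3CO2H, CH2Cl2, 0 °C → rt
Reagents that add atoms: none
Why: Ti(OiPr)4 and (S)-BINOL give a chiral tetravalent titanium binaphtholate that binds the aldehyde of 10, and the unsubstituted terminal CH2 of diene 8 adds to it in a Mukaiyama aldol reaction that forms C2–C3 and, after silyl transfer, the adduct 11. CF3CO2H then removes both silyl groups to give the δ-hydroxy β-diketone 12, whose carbinol oxygen adds to the ring carbonyl (the future C8a); loss of water toward C4a forms O1–C8a and the vinylogous ester 13. The closest known reaction type is the titanium–BINOL-catalysed aldol addition of 1,3-bis(silyloxy)dienes and of 1-alkoxy-3-silyloxydienes to aryl aldehydes followed by acid cyclisation to 2-aryl-2,3-dihydro-4H-pyran-4-ones, a formal hetero-Diels–Alder reaction. Ring C, the only ring formed, closes in the 6-exo-trig mode by attack of the hydroxyl on the C=O carbon, and dehydration follows. C2, the only new stereocentre, is controlled by the catalyst: the binaphtholate shields one face of the bound aldehyde, and the (S)-ligand is expected to leave the Si face open, which gives the S carbinol. Since the C2–O bond is never broken during cyclisation, this configuration should pass unchanged into 13. The step needs site selectivity in the diene and chemoselectivity in the closure: the terminal methylene is the only unhindered nucleophilic carbon because the internal diene carbon (future C4a) is fully substituted, and only the ring carbonyl lies at the distance that gives a six-membered ring. The acid treatment is kept cold and short so that the electron-rich benzylic carbinol does not ionise before it cyclises.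

Step 8
Reactants: 13 (S)-2-(3-benzyloxy-4,5-dimethoxyphenyl)-7,8-dimethoxy-2,3,5,6-tetrahydro-4H-chromen-4-one
Product: 14 (S)-2-(3-benzyloxy-4,5-dimethoxyphenyl)-7,8-dimethoxychroman-4-one
Conditions: DDQ (1.05 equiv), toluene, 0 °C → rt
Reagents that add atoms: none
Why: Dehydrogenation of a cyclohexa-1,3-diene by a high-potential quinone: hydride is taken from C5 to give a cation delocalised over C8a and C7 and stabilised by O1 and the C7 methoxy group, and loss of the C6 proton gives the arene; the gain of aromaticity should make this much faster than attack on the C2–H or C3–H bonds, and a plain benzyl ether is not electron-rich enough to be cleaved.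

Step 9
Reactants: 14 (S)-2-(3-benzyloxy-4,5-dimethoxyphenyl)-7,8-dimethoxychroman-4-one
Product: 15 (S)-2-(3-hydroxy-4,5-dimethoxyphenyl)-7,8-dimethoxychroman-4-one
Conditions: H2 (1 atm), 10% Pd/C, EtOAc, rt
Reagents that add atoms: none
Why: Hydrogenolysis of an aryl benzyl ether on palladium under neutral conditions; no base is present, so ring C cannot open and C2 keeps its configuration, and at 1 atm the aryl ketone and the cyclic benzylic C2–O1 bond should react far more slowly than the O-benzyl group.

## Compound list

1 | pyrogallol (benzene-1,2,3-triol) | Oc1cccc(O)c1O | starting material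
2 | dihydropyrogallol (2,3-dihydroxycyclohex-2-en-1-one) | O=C1CCCC(O)=C1O | intermediate
3 | 2,3-dimethoxycyclohex-2-en-1-one | COC1=C(OC)C(=O)CCC1 | intermediate
4 | lithium 5,6-dimethoxycyclohexa-1,5-dien-1-olate (kinetic α′-enolate of 3) | COC1=C(OC)C(O[Li])=CCC1 | intermediate (not isolated)
5 | 6-acetyl-2,3-dimethoxycyclohex-2-en-1-one (enolised 1,3-diketone; C6 carries no defined configuration) | CC(=O)C1CCC(OC)=C(OC)C1=O | intermediate
6 | 1-[3,4-dimethoxy-2-(trimethylsilyloxy)cyclohexa-1,3-dien-1-yl]ethan-1-one | CC(=O)C1=C(O[Si](C)(C)C)C(OC)=C(OC)CC1 | intermediate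
7 | lithium 1-[3,4-dimethoxy-2-(trimethylsilyloxy)cyclohexa-1,3-dien-1-yl]ethen-1-olate | C=C(O[Li])C1=C(O[Si](C)(C)C)C(OC)=C(OC)CC1 | intermediate (not isolated)
8 | 3,4-dimethoxy-2-(trimethylsilyloxy)-1-[1-(trimethylsilyloxy)ethenyl]cyclohexa-1,3-diene | C=C(O[Si](C)(C)C)C1=C(O[Si](C)(C)C)C(OC)=C(OC)CC1 | intermediate
9 | 3-hydroxy-4,5-dimethoxybenzaldehyde | COc1cc(C=O)cc(O)c1OC | starting material
10 | 3-benzyloxy-4,5-dimethoxybenzaldehyde | COc1cc(C=O)cc(OCc2ccccc2)c1OC | intermediate
11 | (3S)-3-(3-benzyloxy-4,5-dimethoxyphenyl)-1-[3,4-dimethoxy-2-(trimethylsilyloxy)cyclohexa-1,3-dien-1-yl]-3-(trimethylsilyloxy)propan-1-one | COC1=C(OC)C(O[Si](C)(C)C)=C(CC1)C(=O)C[C@H](O[Si](C)(C)C)c1cc(OC)c(OC)c(OCc2ccccc2)c1 | intermediate (not isolated)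
12 | 6-[(3S)-3-(3-benzyloxy-4,5-dimethoxyphenyl)-3-hydroxypropanoyl]-2,3-dimethoxycyclohex-2-en-1-one (C6 of the ring enolisable, not defined) | COC1=C(OC)C(=O)C(CC1)C(=O)C[C@H](O)c1cc(OC)c(OC)c(OCc2ccccc2)c1 | intermediate (not isolated)
13 | (S)-2-(3-benzyloxy-4,5-dimethoxyphenyl)-7,8-dimethoxy-2,3,5,6-tetrahydro-4H-chromen-4-one | COC1=C(OC)C2=C(CC1)C(=O)C[C@@H](c1cc(OC)c(OC)c(OCc3ccccc3)c1)O2 | intermediate
14 | (S)-2-(3-benzyloxy-4,5-dimethoxyphenyl)-7,8-dimethoxychroman-4-one | COc1cc([C@@H]2CC(=O)c3ccc(OC)c(OC)c3O2)cc(OCc2ccccc2)c1OC | intermediate
15 | (S)-2-(3-hydroxy-4,5-dimethoxyphenyl)-7,8-dimethoxychroman-4-one | COc1cc([C@@H]2CC(=O)c3ccc(OC)c(OC)c3O2)cc(O)c1OC | target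

## Step count and least certain steps

Total: 9 steps. Longest linear sequence: 8 steps (steps 1–5 and 7–9); step 6 is a one-step side branch.

**Step 7 (key step).** Three processes could spoil it:
- Poor facial selectivity or slow turnover, because the nucleophilic methylene of 8 sits next to a fully substituted carbon and the chelating aldol product can hold on to titanium.
- Ionisation of the electron-rich benzylic carbinol under CF3CO2H, followed by elimination and non-selective reclosure, which would erode the configuration at C2.
- Hydrolysis of the dienol ether of ring A by the water released in the cyclisation.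

The fallback sets the stereocentre in a separate, established step and joins the pieces afterwards. It sets out from 10 and from 3 and comes back to the route at 13. A Roskamp reaction of 10 with ethyl diazoacetate and catalytic SnCl2 should give ethyl 3-(3-benzyloxy-4,5-dimethoxyphenyl)-3-oxopropanoate F1. Noyori hydrogenation with RuCl2[(R)-BINAP] in ethanol should give ethyl (3S)-3-(3-benzyloxy-4,5-dimethoxyphenyl)-3-hydroxypropanoate F2; the same spatial sense that gives (R)-3-hydroxybutanoates corresponds to S here because the aryl group outranks the CH2 group. Silylation with tert-butyldimethylsilyl chloride and imidazole gives ethyl (3S)-3-(3-benzyloxy-4,5-dimethoxyphenyl)-3-(tert-butyldimethylsilyloxy)propanoate F3. Reduction with iBu2AlH at −78 °C gives (3S)-3-(3-benzyloxy-4,5-dimethoxyphenyl)-3-(tert-butyldimethylsilyloxy)propanal F4. Aldol addition of the lithium enolate 4 (from 3, as in step 3) gives 6-[(3S)-3-(3-benzyloxy-4,5-dimethoxyphenyl)-3-(tert-butyldimethylsilyloxy)-1-hydroxypropyl]-2,3-dimethoxycyclohex-2-en-1-one F5 as a mixture at the two new centres. Dess–Martin oxidation converges this mixture on 6-[(3S)-3-(3-benzyloxy-4,5-dimethoxyphenyl)-3-(tert-butyldimethylsilyloxy)propanoyl]-2,3-dimethoxycyclohex-2-en-1-one F6. CF3CO2H in wet CH2Cl2 then removes the silyl group and cyclodehydrates through 12 to 13. This detour needs neither 6 nor 8.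

**Step 5.** If silicon in 6 sits on the acetyl oxygen, the amide base may remove a γ-proton at C4 instead of a methyl proton and give an isomeric triene. Silyl groups may also be lost to moisture during isolation of the crude diene. The fallback fixes the regiochemistry in a stable, separable enol ether. It sets out from 5 and returns at 13. O-methylation of 5 (Me2SO4, K2CO3, acetone) and chromatographic separation from the regioisomeric enol ether should give 1-(2,3,4-trimethoxycyclohexa-1,3-dien-1-yl)ethan-1-one F7. This is a plain methyl ketone, and LiN(iPr)2 followed by Me3SiCl should convert it into trimethyl{[1-(2,3,4-trimethoxycyclohexa-1,3-dien-1-yl)ethenyl]oxy}silane F8, a 1-alkoxy-3-silyloxydiene. Under the conditions of step 7, F8 and 10 should give 13, the ring closing by addition of the carbinol oxygen to the β-methoxy enone and loss of methanol instead of water.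

**Step 8.** The quinone may abstract hydride at C2, or dehydrogenate C2–C3 toward the flavone, in competition with aromatisation, and so destroy the stereocentre. The fallback sets out from 13 and returns at 15. Heating 13 with Pd/C in ethanol under argon is a catalytic transfer hydrogenolysis of the kind that uses cyclohexadienes as hydrogen donors. Here the dihydro ring A is the donor: it aromatises on palladium and the hydrogen it gives up cleaves the benzyl ether, so steps 8 and 9 merge and no new compound is made (F0).

**Step 3.** Proton transfer from the acidic 1,3-diketone product to unreacted enolate, or competing O-acylation, may limit conversion. The fallback sets out from 3 and returns at 5. Aldol addition of enolate 4 to acetaldehyde at −78 °C should give 6-(1-hydroxyethyl)-2,3-dimethoxycyclohex-2-en-1-one F9 as a diastereomer mixture, and Dess–Martin oxidation of the secondary alcohol then gives 5.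

## Further compounds

F1 | step 7 | ethyl 3-(3-benzyloxy-4,5-dimethoxyphenyl)-3-oxopropanoate | CCOC(=O)CC(=O)c1cc(OC)c(OC)c(OCc2ccccc2)c1
F2 | step 7 | ethyl (3S)-3-(3-benzyloxy-4,5-dimethoxyphenyl)-3-hydroxypropanoate | CCOC(=O)C[C@H](O)c1cc(OC)c(OC)c(OCc2ccccc2)c1
F3 | step 7 | ethyl (3S)-3-(3-benzyloxy-4,5-dimethoxyphenyl)-3-(tert-butyldimethylsilyloxy)propanoate | CCOC(=O)C[C@H](O[Si](C)(C)C(C)(C)C)c1cc(OC)c(OC)c(OCc2ccccc2)c1
F4 | step 7 | (3S)-3-(3-benzyloxy-4,5-dimethoxyphenyl)-3-(tert-butyldimethylsilyloxy)propanal | O=CC[C@H](O[Si](C)(C)C(C)(C)C)c1cc(OC)c(OC)c(OCc2ccccc2)c1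
F5 | step 7 | 6-[(3S)-3-(3-benzyloxy-4,5-dimethoxyphenyl)-3-(tert-butyldimethylsilyloxy)-1-hydroxypropyl]-2,3-dimethoxycyclohex-2-en-1-one | COC1=C(OC)C(=O)C(CC1)C(O)C[C@H](O[Si](C)(C)C(C)(C)C)c1cc(OC)c(OC)c(OCc2ccccc2)c1
F6 | step 7 | 6-[(3S)-3-(3-benzyloxy-4,5-dimethoxyphenyl)-3-(tert-butyldimethylsilyloxy)propanoyl]-2,3-dimethoxycyclohex-2-en-1-one | COC1=C(OC)C(=O)C(CC1)C(=O)C[C@H](O[Si](C)(C)C(C)(C)C)c1cc(OC)c(OC)c(OCc2ccccc2)c1
F7 | step 5 | 1-(2,3,4-trimethoxycyclohexa-1,3-dien-1-yl)ethan-1-one | CC(=O)C1=C(OC)C(OC)=C(OC)CC1
F8 | step 5 | trimethyl{[1-(2,3,4-trimethoxycyclohexa-1,3-dien-1-yl)ethenyl]oxy}silane | C=C(O[Si](C)(C)C)C1=C(OC)C(OC)=C(OC)CC1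
F0 | step 8 | none | none
F9 | step 3 | 6-(1-hydroxyethyl)-2,3-dimethoxycyclohex-2-en-1-one | CC(O)C1CCC(OC)=C(OC)C1=O
A1 | alternative 1 | 2-(3-benzyloxy-4,5-dimethoxyphenyl)-7,8-dimethoxy-4H-chromen-4-one | COc1cc(-c2cc(=O)c3ccc(OC)c(OC)c3o2)cc(OCc2ccccc2)c1OC
A2 | alternative 1 | 6-iodo-2,3-dimethoxyphenol | COc1ccc(I)c(O)c1OC
A3 | alternative 1 | 1-(benzyloxy)-5-ethynyl-2,3-dimethoxybenzene | C#Cc1cc(OC)c(OC)c(OCc2ccccc2)c1
A4 | alternative 1 | carbon monoxide | [C-]#[O+]
A5 | alternative 2 | (S)-2-(3-benzyloxy-4,5-dimethoxyphenyl)-7-methoxy-8-(4,4,5,5-tetramethyl-1,3,2-dioxaborolan-2-yl)chroman-4-one | COc1cc([C@@H]2CC(=O)c3ccc(OC)c(B4OC(C)(C)C(C)(C)O4)c3O2)cc(OCc2ccccc2)c1OC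
A6 | alternative 2 | 6-iodo-3-methoxy-2-(4,4,5,5-tetramethyl-1,3,2-dioxaborolan-2-yl)phenyl trifluoromethanesulfonate | COc1ccc(I)c(OS(=O)(=O)C(F)(F)F)c1B1OC(C)(C)C(C)(C)O1
A7 | alternative 2 | methyl (S)-3-(3-benzyloxy-4,5-dimethoxyphenyl)-3-hydroxypropanoate | COC(=O)C[C@H](O)c1cc(OC)c(OC)c(OCc2ccccc2)c1
A8 | alternative 3 | (2S,4S)-2-(3-benzyloxy-4,5-dimethoxyphenyl)-7,8-dimethoxychroman-4-ol | COc1cc([C@@H]2C[C@H](O)c3ccc(OC)c(OC)c3O2)cc(OCc2ccccc2)c1OC
A9 | alternative 3 | (1S,3S)-1-(2-bromo-3,4-dimethoxyphenyl)-3-(3-benzyloxy-4,5-dimethoxyphenyl)propane-1,3-diol | COc1cc([C@@H](O)C[C@H](O)c2ccc(OC)c(OC)c2Br)cc(OCc2ccccc2)c1OC
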